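The 14-membered carbocycle and the 1,2-dioxane share two atoms, C8 and C11 (cembrane numbering); the dioxane's ethano unit C9–C10 is disconnected from both. One flask stitches it in: vinylmagnesium bromide adds to the C11 enal of an acyclic lactone (C10–C11), 9-BBN hydroborates the new vinyl group, and an intramolecular B-alkyl Suzuki coupling with the C8 (Z)-iodoalkene (C8–C9) closes the carbocycle. The precursor is a cis-α-methylene-γ-butyrolactone carrying a (Z)-enal arm and a (Z)-vinyl iodide arm. The resulting C7=C8 alkene and C11 carbinol are then turned into the peroxide bridge by epoxidation, perhydrolysis at C8 and O-alkylation at C11.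

Key step: step 13

Remark: cembrane numbering is used throughout (C1–C2 lactone ring fusion with the ring oxygen on C2, C3=C4, C7 acetoxy carbon, C8 and C11 peroxide carbons, C12=C13, C15=C17 exocyclic methylene, C16 lactone carbonyl), the target being (1S,2S,3E,7R,8R,11S,12Z); the reagent-controlled steps 11, 15 and 16 are assumed to follow their usual facial models.

Step 1
Reactants: 1 geranyl acetate
Product: 2 (2E)-3-methyl-6-oxohex-2-en-1-yl acetate
Conditions: O3, pyridine, CH2Cl2, −78 °C; then Me2S, −78 °C → rt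
Reagents that add atoms: ozone, [O-][O+]=O
Why: Ozonolysis should cleave the electron-rich 6,7-alkene selectively, because the 2,3-alkene is deactivated by the allylic acetate.

Step 2
Reactants: 2 (2E)-3-methyl-6-oxohex-2-en-1-yl acetate; 3 ethyltriphenylphosphonium iodide
Product: 4 (2E,6Z)-7-iodo-3-methylocta-2,6-dien-1-yl acetate
Conditions: n-BuLi, THF, rt; I2, −78 °C; NaN(SiMe3)2, −20 °C; then 2, −78 → −20 °C
Reagents that add atoms: iodine, [I][I]
Why: Stork–Zhao olefination with the α-iodo ylide should give the (Z)-2-iodoalkene (iodine cis to the chain) under kinetic control, the acetate being inert at low temperature.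

Step 3
Reactants: 4 (2E,6Z)-7-iodo-3-methylocta-2,6-dien-1-yl acetate
Product: 5 (2E,6Z)-7-iodo-3-methylocta-2,6-dien-1-ol
Conditions: K2CO3, MeOH, 0 °C → rt
Reagents that add atoms: none
Why: Base-catalysed transesterification (methanolysis) should free the allylic alcohol without touching the vinyl iodide.

Step 4
Reactants: 5 (2E,6Z)-7-iodo-3-methylocta-2,6-dien-1-ol
Product: 6 (2E,6Z)-7-iodo-3-methylocta-2,6-dienal
Conditions: MnO2, CH2Cl2, rt
Reagents that add atoms: none
Why: Allylic oxidation with MnO2 should give the (E)-enal without double-bond isomerisation.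

Step 5
Reactants: 7 (3-bromopropoxy)(tert-butyl)dimethylsilane; 8 triphenylphosphine
Product: 9 [3-(tert-butyldimethylsilyloxy)propyl]triphenylphosphonium bromide
Conditions: MeCN, reflux
Reagents that add atoms: none
Why: SN2 quaternisation of the phosphine by the primary bromide should give the Wittig salt.

Step 6
Reactants: 9 [3-(tert-butyldimethylsilyloxy)propyl]triphenylphosphonium bromide; 10 1,1-dimethoxypropan-2-one
Product: 11 (Z)-tert-butyl[(5,5-dimethoxy-4-methylpent-3-en-1-yl)oxy]dimethylsilane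
Conditions: NaN(SiMe3)2, THF, −78 °C; then 10, −78 °C → rt
Reagents that add atoms: none
Why: Wittig reaction of a non-stabilised ylide with an α,α-dialkoxy ketone should place the ylide chain cis to the acetal carbon, setting the (Z)-C12=C13 geometry.

Step 7
Reactants: 11 (Z)-tert-butyl[(5,5-dimethoxy-4-methylpent-3-en-1-yl)oxy]dimethylsilane
Product: 12 (3Z)-5,5-dimethoxy-4-methylpent-3-en-1-ol
Conditions: Bu4NF, THF, 0 °C
Reagents that add atoms: none
Why: Fluoride desilylation should free the primary alcohol while the base-stable acetal survives.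

Step 8
Reactants: 12 (3Z)-5,5-dimethoxy-4-methylpent-3-en-1-ol
Product: 13 (3Z)-5,5-dimethoxy-4-methylpent-3-enal
Conditions: Dess–Martin periodinane, pyridine, CH2Cl2, 0 °C
Reagents that add atoms: none
Why: Buffered Dess–Martin oxidation should give the β,γ-unsaturated aldehyde without moving the alkene into conjugation.

Step 9
Reactants: 13 (3Z)-5,5-dimethoxy-4-methylpent-3-enal; 14 methyl acrylate
Product: 15 methyl (5Z)-3-hydroxy-7,7-dimethoxy-6-methyl-2-methylidenehept-5-enoate (racemic)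
Conditions: DABCO, MeOH, rt
Reagents that add atoms: none
Why: Morita–Baylis–Hillman reaction should join the acrylate α-carbon to the aldehyde; the carbinol centre is racemic but is erased in step 10.

Step 10
Reactants: 15 methyl (5Z)-3-hydroxy-7,7-dimethoxy-6-methyl-2-methylidenehept-5-enoate
Product: 17 methyl (2Z,5Z)-2-(bromomethyl)-7,7-dimethoxy-6-methylhepta-2,5-dienoate, via allylic mesylate 16 (not isolated)
Conditions: MsCl, Et3N, CH2Cl2, −40 °C; then LiBr, acetone, 0 °C
Reagents that add atoms: lithium bromide, [Li+].[Br-]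
Why: Mesylation followed by SN2' displacement with bromide should give the thermodynamically favoured (Z)-2-(bromomethyl)enoate under neutral conditions that spare the acetal.

Step 11
Reactants: 6 (2E,6Z)-7-iodo-3-methylocta-2,6-dienal; 17 methyl (2Z,5Z)-2-(bromomethyl)-7,7-dimethoxy-6-methylhepta-2,5-dienoate
Product: 19 (4S,5S)-4-[(2Z)-4,4-dimethoxy-3-methylbut-2-en-1-yl]-5-[(1E,5Z)-6-iodo-2-methylhepta-1,5-dien-1-yl]-3-methylideneoxolan-2-one, via silylated hydroxy ester 18 (not isolated)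
Conditions: CrCl2 (10 mol%, nickel-free), chiral 1,8-bis(oxazolinyl)carbazole ligand (12 mol%, antipode for Re-face attack), iPr2NEt (30 mol%), Mn, Me3SiCl, THF, 0 °C → rt; then Bu4NF, THF, 0 °C
Reagents that add atoms: none
Why: Catalytic asymmetric Nozaki–Hiyama–Kishi-type 2-(alkoxycarbonyl)allylation (chromium Barbier reaction) should pass through a closed chair transition state of the ester-chelated allylchromium to give the syn adduct, the ligand directing Re-face attack at C2 (2S, hence 1S), and desilylation should close the cis lactone.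

Step 12
Reactants: 19 (4S,5S)-4-[(2Z)-4,4-dimethoxy-3-methylbut-2-en-1-yl]-5-[(1E,5Z)-6-iodo-2-methylhepta-1,5-dien-1-yl]-3-methylideneoxolan-2-one
Product: 20 (4S,5S)-5-[(1E,5Z)-6-iodo-2-methylhepta-1,5-dien-1-yl]-3-methylidene-4-[(2Z)-3-methyl-4-oxobut-2-en-1-yl]oxolan-2-one
Conditions: oxalic acid, THF/H2O, 0 °C → rt
Reagents that add atoms: water, O
Why: Mild acid hydrolysis of the labile allylic dimethyl acetal should unveil the (Z)-enal without Z to E isomerisation.

Step 13
Reactants: 20 (4S,5S)-5-[(1E,5Z)-6-iodo-2-methylhepta-1,5-dien-1-yl]-3-methylidene-4-[(2Z)-3-methyl-4-oxobut-2-en-1-yl]oxolan-2-one; 21 vinylmagnesium bromide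
Product: 26 (1S,2S,3E,7Z,12Z)-11-hydroxycembra-3,7,12,15(17)-tetraen-16,2-olide (both C11 epimers), via bromomagnesium alkoxide 22 (not isolated), via trimethylsilyl ether 23 (not isolated), via B-alkyl-9-BBN borane 24 (not isolated), via macrocyclic silyl ether 25 (not isolated)
Conditions: CH2=CHMgBr (1.05 equiv), THF, −78 °C; Me3SiCl, −78 → 0 °C; 9-BBN, THF, 0 °C → rt; slow addition to Pd(dppf)Cl2 (10 mol%), AsPh3, Cs2CO3, DMF/THF/H2O, 45 °C, 0.002 M; aq. citric acid work-up
Reagents that add atoms: none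
Why: Vinylmagnesium bromide adds 1,2 to the C11 aldehyde (C10–C11 bond), the alkoxide is capped in situ as its trimethylsilyl ether, 9-BBN hydroborates the only monosubstituted alkene with boron on C9, and zerovalent palladium then inserts into the C8–I bond, accepts the alkyl group from the base-activated borane and reductively eliminates (C8–C9 bond). The closest known reaction types are carbonyl vinylation and B-alkyl Suzuki–Miyaura macrocyclisation, here telescoped in one flask. The 14-membered carbocycle is closed by intramolecular C(sp3)–C(sp2) cross-coupling through a large palladacycle, with retention of the vinyl iodide geometry so that C7=C8 is Z. The one new stereocentre, C11, is formed without control on purpose, because both epimers converge on one enone in step 14 and C11 is set again in step 16. The step needs aldehyde-over-lactone selectivity for the Grignard reagent (secured by −78 °C and one equivalent), selectivity of 9-BBN for the terminal vinyl group over the trisubstituted alkenes and the electron-poor exocyclic enoate (steric and electronic bias), and ring closure over oligomerisation (slow addition at high dilution).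

Step 14
Reactants: 26 (1S,2S,3E,7Z,12Z)-11-hydroxycembra-3,7,12,15(17)-tetraen-16,2-olide (both C11 epimers)
Product: 27 (1S,2S,3E,7Z,12Z)-11-oxocembra-3,7,12,15(17)-tetraen-16,2-olide
Conditions: MnO2, CH2Cl2, rt
Reagents that add atoms: none
Why: Allylic oxidation with MnO2 should funnel both C11 epimers into a single (Z)-enone.

Step 15
Reactants: 27 (1S,2S,3E,7Z,12Z)-11-oxocembra-3,7,12,15(17)-tetraen-16,2-olide
Product: 28 (1S,2S,3E,7R,8S,12Z)-7,8-epoxy-11-oxocembra-3,12,15(17)-trien-16,2-olide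
Conditions: D-fructose-derived Shi ketone (30 mol%), KHSO5, K2CO3, Bu4NHSO4, MeCN/CH2(OMe)2/aq. buffer pH 10.5, 0 °C
Reagents that add atoms: potassium peroxymonosulfate, [K+].[O-]S(=O)(=O)OO
Why: Shi epoxidation should pick the only isolated electron-rich alkene (C3=C4 is deactivated by the allylic lactone oxygen, C12=C13 and C15=C17 are conjugated to carbonyls), and the spiro transition state of the chiral dioxirane should deliver oxygen to the face that gives the cis (7R,8S)-epoxide.

Step 16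
Reactants: 28 (1S,2S,3E,7R,8S,12Z)-7,8-epoxy-11-oxocembra-3,12,15(17)-trien-16,2-olide
Product: 29 (1S,2S,3E,7R,8S,11S,12Z)-7,8-epoxy-11-hydroxycembra-3,12,15(17)-trien-16,2-olide
Conditions: (R)-2-methyl-CBS-oxazaborolidine (20 mol%), catecholborane, toluene, −78 °C
Reagents that add atoms: none
Why: Corey–Bakshi–Shibata reduction with the α-methylalkenyl group as the large substituent should give the (11S)-allylic alcohol, catecholborane at −78 °C sparing the epoxide and the enoate.

Step 17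
Reactants: 29 (1S,2S,3E,7R,8S,11S,12Z)-7,8-epoxy-11-hydroxycembra-3,12,15(17)-trien-16,2-olide
Product: 30 (1S,2S,3E,7R,8S,11R,12Z)-11-chloro-7,8-epoxycembra-3,12,15(17)-trien-16,2-olide
Conditions: PPh3, hexachloroacetone, CH2Cl2, −20 → 0 °C
Reagents that add atoms: hexachloroacetone, ClC(Cl)(Cl)C(=O)C(Cl)(Cl)Cl
Why: Appel-type chlorination with PPh3 and hexachloroacetone should convert the allylic alcohol into the chloride by SN2 with inversion (11R) and without allylic transposition, under neutral conditions that spare the epoxide.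

Step 18
Reactants: 30 (1S,2S,3E,7R,8S,11R,12Z)-11-chloro-7,8-epoxycembra-3,12,15(17)-trien-16,2-olide
Product: 31 (1S,2S,3E,7R,8R,11R,12Z)-11-chloro-8-hydroperoxy-7-hydroxycembra-3,12,15(17)-trien-16,2-olide
Conditions: H2O2 (anhydrous, Et2O), H3PMo12O40 (cat.), Et2O, 0 °C
Reagents that add atoms: hydrogen peroxide, OO
Why: Acid-catalysed perhydrolysis of the trisubstituted epoxide should open it at the tertiary carbon C8 with inversion, giving the (8R)-hydroperoxide and the (7R)-carbinol.

Step 19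
Reactants: 31 (1S,2S,3E,7R,8R,11R,12Z)-11-chloro-8-hydroperoxy-7-hydroxycembra-3,12,15(17)-trien-16,2-olide
Product: 32 (1S,2S,3E,7R,8R,11S,12Z)-8,11-epidioxy-7-hydroxycembra-3,12,15(17)-trien-16,2-olide
Conditions: Cs2CO3, DMF, 0 °C, 0.005 M
Reagents that add atoms: none
Why: Intramolecular O-alkylation of the hydroperoxide anion (6-exo-tet SN2) should invert C11 to S and close the cis-bridged 1,2-dioxane, the more acidic hydroperoxide being ionised in preference to the C7 hydroxyl.

Step 20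
Reactants: 32 (1S,2S,3E,7R,8R,11S,12Z)-8,11-epidioxy-7-hydroxycembra-3,12,15(17)-trien-16,2-olide
Product: 33 (1S,2S,3E,7R,8R,11S,12Z)-7-acetoxy-8,11-epidioxycembra-3,12,15(17)-trien-16,2-olide
Conditions: Ac2O, DMAP, pyridine, CH2Cl2, 0 °C → rt
Reagents that add atoms: acetic anhydride, CC(=O)OC(C)=O
Why: DMAP-catalysed acylation of the secondary C7 alcohol should give the target, the dialkyl peroxide being inert to these conditions.

Compound list
1 | geranyl acetate | CC(C)=CCC/C(C)=C/COC(C)=O | starting material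
2 | (2E)-3-methyl-6-oxohex-2-en-1-yl acetate | O=CCC/C(C)=C/COC(C)=O | intermediate
3 | ethyltriphenylphosphonium iodide | CC[P+](c1ccccc1)(c1ccccc1)c1ccccc1.[I-] | starting material
4 | (2E,6Z)-7-iodo-3-methylocta-2,6-dien-1-yl acetate | C/C(I)=C/CC/C(C)=C/COC(C)=O | intermediate
5 | (2E,6Z)-7-iodo-3-methylocta-2,6-dien-1-ol | C/C(I)=C/CC/C(C)=C/CO | intermediate
6 | (2E,6Z)-7-iodo-3-methylocta-2,6-dienal | C/C(I)=C/CC/C(C)=C/C=O | intermediate
7 | (3-bromopropoxy)(tert-butyl)dimethylsilane | CC(C)(C)[Si](C)(C)OCCCBr | starting material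
8 | triphenylphosphine | c1ccc(cc1)P(c1ccccc1)c1ccccc1 | starting material
9 | [3-(tert-butyldimethylsilyloxy)propyl]triphenylphosphonium bromide | CC(C)(C)[Si](C)(C)OCCC[P+](c1ccccc1)(c1ccccc1)c1ccccc1.[Br-] | intermediate
10 | 1,1-dimethoxypropan-2-one | CC(=O)C(OC)OC | starting material
11 | (Z)-tert-butyl[(5,5-dimethoxy-4-methylpent-3-en-1-yl)oxy]dimethylsilane | CC(C)(C)[Si](C)(C)OCC/C=C(/C)C(OC)OC | intermediate
12 | (3Z)-5,5-dimethoxy-4-methylpent-3-en-1-ol | OCC/C=C(/C)C(OC)OC | intermediate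
13 | (3Z)-5,5-dimethoxy-4-methylpent-3-enal | O=CC/C=C(/C)C(OC)OC | intermediate
14 | methyl acrylate | C=CC(=O)OC | starting material
15 | methyl (5Z)-3-hydroxy-7,7-dimethoxy-6-methyl-2-methylidenehept-5-enoate (racemic) | COC(=O)C(=C)C(O)C/C=C(/C)C(OC)OC | intermediate
16 | methyl (5Z)-3-(methanesulfonyloxy)-7,7-dimethoxy-6-methyl-2-methylidenehept-5-enoate (not isolated) | COC(=O)C(=C)C(OS(C)(=O)=O)C/C=C(/C)C(OC)OC | intermediate
17 | methyl (2Z,5Z)-2-(bromomethyl)-7,7-dimethoxy-6-methylhepta-2,5-dienoate | BrC/C(C(=O)OC)=C\C/C=C(/C)C(OC)OC | intermediate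
18 | methyl (3S,4S,5E,9Z)-3-[(2Z)-4,4-dimethoxy-3-methylbut-2-en-1-yl]-10-iodo-6-methyl-2-methylidene-4-(trimethylsilyloxy)undeca-5,9-dienoate (not isolated) | COC(=O)C(=C)[C@H](C/C=C(/C)C(OC)OC)[C@@H](O[Si](C)(C)C)/C=C(\C)CC/C=C(/C)I | intermediate
19 | (4S,5S)-4-[(2Z)-4,4-dimethoxy-3-methylbut-2-en-1-yl]-5-[(1E,5Z)-6-iodo-2-methylhepta-1,5-dien-1-yl]-3-methylideneoxolan-2-one | C=C1C(=O)O[C@@H](/C=C(\C)CC/C=C(/C)I)[C@H]1C/C=C(/C)C(OC)OC | intermediate
20 | (4S,5S)-5-[(1E,5Z)-6-iodo-2-methylhepta-1,5-dien-1-yl]-3-methylidene-4-[(2Z)-3-methyl-4-oxobut-2-en-1-yl]oxolan-2-one | C=C1C(=O)O[C@@H](/C=C(\C)CC/C=C(/C)I)[C@H]1C/C=C(/C)C=O | intermediate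
21 | vinylmagnesium bromide | C=C[Mg]Br | starting material
22 | bromomagnesium alkoxide of (4S,5S)-4-[(2Z)-4-hydroxy-3-methylhexa-2,5-dien-1-yl]-5-[(1E,5Z)-6-iodo-2-methylhepta-1,5-dien-1-yl]-3-methylideneoxolan-2-one (C4' epimers, not isolated) | C=C1C(=O)O[C@@H](/C=C(\C)CC/C=C(/C)I)[C@H]1C/C=C(/C)C(O[Mg]Br)C=C | intermediate
23 | (4S,5S)-5-[(1E,5Z)-6-iodo-2-methylhepta-1,5-dien-1-yl]-3-methylidene-4-[(2Z)-3-methyl-4-(trimethylsilyloxy)hexa-2,5-dien-1-yl]oxolan-2-one (not isolated) | C=C1C(=O)O[C@@H](/C=C(\C)CC/C=C(/C)I)[C@H]1C/C=C(/C)C(O[Si](C)(C)C)C=C | intermediate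
24 | (4S,5S)-4-[(2Z)-6-(9-borabicyclo[3.3.1]nonan-9-yl)-3-methyl-4-(trimethylsilyloxy)hex-2-en-1-yl]-5-[(1E,5Z)-6-iodo-2-methylhepta-1,5-dien-1-yl]-3-methylideneoxolan-2-one (not isolated) | C=C1C(=O)O[C@@H](/C=C(\C)CC/C=C(/C)I)[C@H]1C/C=C(/C)C(O[Si](C)(C)C)CCB1C2CCCC1CCC2 | intermediate
25 | (1S,2S,3E,7Z,12Z)-11-(trimethylsilyloxy)cembra-3,7,12,15(17)-tetraen-16,2-olide (C11 epimers, not isolated) | C=C1C(=O)O[C@H]2/C=C(\C)CC/C=C(/C)CCC(O[Si](C)(C)C)/C(C)=C\C[C@@H]12 | intermediate
26 | (1S,2S,3E,7Z,12Z)-11-hydroxycembra-3,7,12,15(17)-tetraen-16,2-olide (both C11 epimers) | C=C1C(=O)O[C@H]2/C=C(\C)CC/C=C(/C)CCC(O)/C(C)=C\C[C@@H]12 | intermediate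
27 | (1S,2S,3E,7Z,12Z)-11-oxocembra-3,7,12,15(17)-tetraen-16,2-olide | C=C1C(=O)O[C@H]2/C=C(\C)CC/C=C(/C)CCC(=O)/C(C)=C\C[C@@H]12 | intermediate
28 | (1S,2S,3E,7R,8S,12Z)-7,8-epoxy-11-oxocembra-3,12,15(17)-trien-16,2-olide | C=C1C(=O)O[C@H]2/C=C(\C)CC[C@H]3O[C@@]3(C)CCC(=O)/C(C)=C\C[C@@H]12 | intermediate
29 | (1S,2S,3E,7R,8S,11S,12Z)-7,8-epoxy-11-hydroxycembra-3,12,15(17)-trien-16,2-olide | C=C1C(=O)O[C@H]2/C=C(\C)CC[C@H]3O[C@@]3(C)CC[C@H](O)/C(C)=C\C[C@@H]12 | intermediate
30 | (1S,2S,3E,7R,8S,11R,12Z)-11-chloro-7,8-epoxycembra-3,12,15(17)-trien-16,2-olide | C=C1C(=O)O[C@H]2/C=C(\C)CC[C@H]3O[C@@]3(C)CC[C@@H](Cl)/C(C)=C\C[C@@H]12 | intermediate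
31 | (1S,2S,3E,7R,8R,11R,12Z)-11-chloro-8-hydroperoxy-7-hydroxycembra-3,12,15(17)-trien-16,2-olide | C=C1C(=O)O[C@H]2/C=C(\C)CC[C@@H](O)[C@](C)(OO)CC[C@@H](Cl)/C(C)=C\C[C@@H]12 | intermediate
32 | (1S,2S,3E,7R,8R,11S,12Z)-8,11-epidioxy-7-hydroxycembra-3,12,15(17)-trien-16,2-olide | C=C1C(=O)O[C@H]2/C=C(\C)CC[C@@H](O)[C@@]3(C)CC[C@H](OO3)/C(C)=C\C[C@@H]12 | intermediate
33 | (1S,2S,3E,7R,8R,11S,12Z)-7-acetoxy-8,11-epidioxycembra-3,12,15(17)-trien-16,2-olide | C=C1C(=O)O[C@H]2/C=C(\C)CC[C@@H](OC(C)=O)[C@@]3(C)CC[C@H](OO3)/C(C)=C\C[C@@H]12 | target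

Total step count: 20. Longest linear sequence: 16 steps (steps 5 to 20).

Steps most likely to fail

Step 13. The Grignard reagent or 9-BBN may attack the α-methylene lactone (conjugate addition, carbonyl addition or hydroboration of the exocyclic enoate), or ring closure may be outpaced by oligomerisation and protodeboronation. The fallback masks the Michael acceptor as a Mannich base; it sets out from 19 and comes back at 26. Dimethylamine in THF should add to 19 to give the amino lactone acetal F1, and oxalic acid hydrolysis should then give the amino enal F2. The same one-flask sequence with 21 would run through the bromomagnesium alkoxide F3, the trimethylsilyl ether F4, the B-alkyl-9-BBN borane F5 and the macrocyclic silyl ether F6 to the macrocyclic amino alcohol F7. Methylation with MeI to the trimethylammonium iodide F8 and elimination with aqueous NaHCO3 should restore the methylene lactone 26.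

Step 19. Base may trigger Kornblum–DeLaMare fragmentation of the hydroperoxide or its conjugate addition to the methylene lactone faster than O-alkylation, or the allylic chloride may ionise and lose configuration. The fallback reverses the order in which the two C–O bonds are made; it sets out from 30 and comes back at 32. Silver-assisted displacement of the chloride by ethereal H2O2 (AgOCOCF3, Et2O, −20 °C) should give the epoxy hydroperoxide F9, and catalytic camphorsulfonic acid should then drive 6-exo opening of the epoxide at C8 with inversion to give 32.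

Step 11. Facial or syn/anti control by the chiral chromium catalyst may be insufficient with this enal and γ-substituted bromide. The fallback replaces catalyst control by racemic coupling and resolution; it sets out from 6 and 17 and comes back at 19. Ligand-free indium powder in THF/H2O should give the syn adduct as a racemate, the hydroxy ester F10 and its enantiomer F11. Acid-catalysed lactonisation (TsOH, benzene) would give 19 together with its enantiomer F12, and preparative chromatography on a chiral stationary phase would deliver 19.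

Further compounds
F1 | step 13 | (4S,5R)-4-[(2Z)-4,4-dimethoxy-3-methylbut-2-en-1-yl]-3-[(dimethylamino)methyl]-5-[(1E,5Z)-6-iodo-2-methylhepta-1,5-dien-1-yl]oxolan-2-one (C3 epimers) | CN(C)CC1C(=O)O[C@@H](/C=C(\C)CC/C=C(/C)I)[C@H]1C/C=C(/C)C(OC)OC
F2 | step 13 | (4S,5R)-3-[(dimethylamino)methyl]-5-[(1E,5Z)-6-iodo-2-methylhepta-1,5-dien-1-yl]-4-[(2Z)-3-methyl-4-oxobut-2-en-1-yl]oxolan-2-one | CN(C)CC1C(=O)O[C@@H](/C=C(\C)CC/C=C(/C)I)[C@H]1C/C=C(/C)C=O
F3 | step 13 | bromomagnesium alkoxide of the divinyl carbinol from F2 | CN(C)CC1C(=O)O[C@@H](/C=C(\C)CC/C=C(/C)I)[C@H]1C/C=C(/C)C(O[Mg]Br)C=C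
F4 | step 13 | trimethylsilyl ether of the divinyl carbinol from F2 | CN(C)CC1C(=O)O[C@@H](/C=C(\C)CC/C=C(/C)I)[C@H]1C/C=C(/C)C(O[Si](C)(C)C)C=C
F5 | step 13 | B-alkyl-9-BBN borane from F4 | CN(C)CC1C(=O)O[C@@H](/C=C(\C)CC/C=C(/C)I)[C@H]1C/C=C(/C)C(O[Si](C)(C)C)CCB1C2CCCC1CCC2
F6 | step 13 | (1S,2R,3E,7Z,12Z)-17-(dimethylamino)-11-(trimethylsilyloxy)cembra-3,7,12-trien-16,2-olide | CN(C)CC1C(=O)O[C@H]2/C=C(\C)CC/C=C(/C)CCC(O[Si](C)(C)C)/C(C)=C\C[C@@H]12
F7 | step 13 | (1S,2R,3E,7Z,12Z)-17-(dimethylamino)-11-hydroxycembra-3,7,12-trien-16,2-olide | CN(C)CC1C(=O)O[C@H]2/C=C(\C)CC/C=C(/C)CCC(O)/C(C)=C\C[C@@H]12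
F8 | step 13 | trimethylammonium iodide of F7 | C[N+](C)(C)CC1C(=O)O[C@H]2/C=C(\C)CC/C=C(/C)CCC(O)/C(C)=C\C[C@@H]12.[I-]
F9 | step 19 | (1S,2S,3E,7R,8S,11S,12Z)-7,8-epoxy-11-hydroperoxycembra-3,12,15(17)-trien-16,2-olide | C=C1C(=O)O[C@H]2/C=C(\C)CC[C@H]3O[C@@]3(C)CC[C@H](OO)/C(C)=C\C[C@@H]12
F10 | step 11 | methyl (3S,4S,5E,9Z)-3-[(2Z)-4,4-dimethoxy-3-methylbut-2-en-1-yl]-4-hydroxy-10-iodo-6-methyl-2-methylideneundeca-5,9-dienoate | COC(=O)C(=C)[C@H](C/C=C(/C)C(OC)OC)[C@@H](O)/C=C(\C)CC/C=C(/C)I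
F11 | step 11 | methyl (3R,4R,5E,9Z)-3-[(2Z)-4,4-dimethoxy-3-methylbut-2-en-1-yl]-4-hydroxy-10-iodo-6-methyl-2-methylideneundeca-5,9-dienoate | COC(=O)C(=C)[C@@H](C/C=C(/C)C(OC)OC)[C@H](O)/C=C(\C)CC/C=C(/C)I
F12 | step 11 | (4R,5R)-4-[(2Z)-4,4-dimethoxy-3-methylbut-2-en-1-yl]-5-[(1E,5Z)-6-iodo-2-methylhepta-1,5-dien-1-yl]-3-methylideneoxolan-2-one | C=C1C(=O)O[C@H](/C=C(\C)CC/C=C(/C)I)[C@@H]1C/C=C(/C)C(OC)OC
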